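**Retrosynthetic overview**

1. The target comes from its doubly protected enal by one acid treatment that removes the aryl MOM acetal and the trityl ether together; the enal comes from the matching benzodioxane-6-carbaldehyde by a two-carbon Wittig homologation.
2. Feature used: in ring A the carbon carrying the propenal chain has the dioxane oxygen of C8 (Ob; C8 is the CH–CH2OH carbon) para to it and the dioxane oxygen of benzylic C7 (Oa) meta to it. Ring A therefore maps onto 4-fluoro-3-hydroxybenzaldehyde (F marks the Ob carbon, OH is Oa), and the trans C7/C8 pair is what a single SN2 inversion of a cis-oxirane leaves behind.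
3. Key disconnection: the 1,4-dioxane ring is cut at Oa–C7 and at C(aryl)–Ob, giving a cis-(7R,8S)-aryl epoxide and the fluorophenol. In the forward direction, phenoxide opening at C7 and SNAr closure by the C8 alkoxide run in one pot.
4. The epoxide comes from a (Z)-aryl allyl ether by (salen)Mn epoxidation. The alkene comes from Sonogashira coupling of MOM-protected 4-bromo-2,6-dimethoxyphenol with propargyl trityl ether, followed by semihydrogenation.
5. Ring order: both benzene rings are bought; the oxirane is made and then consumed; the 1,4-dioxane, the only ring built for the target, closes in the key step.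

Key step: step 6

Remark on the structure: side-chain atoms carry lignan numbers (C7 benzylic CH, C8 the CH bearing C9H2O). The given SMILES is read as the trans-(7S,8S) isomer, which is (2S,3S) in benzodioxine numbering.

Remark on protection: the phenol is carried as a MOM acetal and the C9 hydroxyl as a trityl ether. Both are inert to carbonate and to the fluoride released in the ring closure, neither can migrate to the C8 alkoxide, and both are removed together by dilute acid. An aryl silyl ether would be at risk from carbonate and fluoride, and a small silyl ether next to the C8 alkoxide could migrate.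

**Route**

Step 1
Reactants: 1 propargyl alcohol (prop-2-yn-1-ol)
Product: 2 3-(triphenylmethoxy)prop-1-yne (propargyl trityl ether)
Conditions: TrCl, Et3N, DMAP (cat.), CH2Cl2, 0 °C to rt
Reagents that add atoms: trityl chloride, ClC(c1ccccc1)(c1ccccc1)c1ccccc1
Why: SN1-type tritylation of a primary alcohol through the trityl cation; the resulting ether is inert to base, fluoride and hypochlorite and cannot shift to a neighbouring alkoxide later on.

Step 2
Reactants: 3 4-bromo-2,6-dimethoxyphenol
Product: 4 5-bromo-1,3-dimethoxy-2-(methoxymethoxy)benzene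
Conditions: MOMCl, iPr2NEt, CH2Cl2, 0 °C to rt
Reagents that add atoms: chloromethyl methyl ether, COCCl
Why: Williamson-type O-alkylation of the phenol by the very reactive α-chloro ether; the MOM acetal withstands carbonate, fluoride and bleach and keeps the para oxygen from opening the later epoxide through a quinone methide.

Step 3
Reactants: 4 5-bromo-1,3-dimethoxy-2-(methoxymethoxy)benzene; 2 3-(triphenylmethoxy)prop-1-yne
Product: 5 1,3-dimethoxy-2-(methoxymethoxy)-5-[3-(triphenylmethoxy)prop-1-yn-1-yl]benzene
Conditions: PdCl2(PPh3)2 (3 mol%), CuI (5 mol%), Et3N/DMF, 80 °C, degassed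
Reagents that add atoms: none
Why: Sonogashira coupling, in which oxidative addition of the aryl bromide to zerovalent palladium, transmetalation from the copper acetylide and reductive elimination form the aryl–alkynyl bond, while the amine base leaves the acetal and the trityl ether alone.

Step 4
Reactants: 5 1,3-dimethoxy-2-(methoxymethoxy)-5-[3-(triphenylmethoxy)prop-1-yn-1-yl]benzene
Product: 6 1,3-dimethoxy-2-(methoxymethoxy)-5-[(1Z)-3-(triphenylmethoxy)prop-1-en-1-yl]benzene
Conditions: H2 (1 atm), Pd/CaCO3/Pb(OAc)2, quinoline, EtOAc, rt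
Reagents that add atoms: none
Why: Lindlar semihydrogenation, in which syn delivery of hydrogen on the lead-poisoned palladium surface stops at the (Z)-alkene and so fixes the cis geometry that the epoxide must carry.

Step 5
Reactants: 6 1,3-dimethoxy-2-(methoxymethoxy)-5-[(1Z)-3-(triphenylmethoxy)prop-1-en-1-yl]benzene
Product: 7 (2R,3S)-2-[3,5-dimethoxy-4-(methoxymethoxy)phenyl]-3-[(triphenylmethoxy)methyl]oxirane (cis; C7 R, C8 S)
Conditions: (R,R)-[N,N'-bis(3,5-di-tert-butylsalicylidene)cyclohexane-1,2-diaminato]MnCl (5 mol%), 4-phenylpyridine N-oxide (20 mol%), aq NaOCl (pH 11.3), CH2Cl2, 0 °C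
Reagents that add atoms: sodium hypochlorite, [Na+].[O-]Cl
Why: Jacobsen–Katsuki epoxidation of a cis-disubstituted aryl alkene, the preferred substrate class for (salen)Mn oxo transfer; the (R,R) ligand should deliver oxygen to the face that makes C7 R and C8 S (the sense known for cis-β-methylstyrene and cis-cinnamates), and the N-oxide additive limits leakage to the trans-epoxide.

Step 6
Reactants: 7 (2R,3S)-2-[3,5-dimethoxy-4-(methoxymethoxy)phenyl]-3-[(triphenylmethoxy)methyl]oxirane; 8 4-fluoro-3-hydroxybenzaldehyde
Product: 10 trans-(2S,3S)-3-[3,5-dimethoxy-4-(methoxymethoxy)phenyl]-2-[(triphenylmethoxy)methyl]-2,3-dihydro-1,4-benzodioxine-6-carbaldehyde, via ring-opened fluoro alkoxide 9 (not isolated)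
Conditions: Cs2CO3 (2 equiv), DMF, 60 °C then 90 °C
Reagents that add atoms: none
Why: Cs2CO3 converts 8 into its phenoxide, which attacks the benzylic carbon C7 of 7 in an SN2 opening anti to the oxirane oxygen to give alkoxide 9, and the C8 alkoxide, now held beside the C–F bond that is para to the formyl group, adds to that carbon and expels fluoride from the Meisenheimer adduct (SNAr). The closest known reaction type is the base-mediated tandem epoxide opening and intramolecular SNAr of ortho-halophenols or ortho-halohydroxypyridines that delivers fused 1,4-dioxanes, and benzylic opening of 3-aryl glycidyl ethers by phenoxides is likewise established. The 1,4-dioxane ring closes in a 6-exo addition–elimination at the aromatic carbon. C7 is the only stereocentre that changes: backside attack on the enantiopure cis-epoxide inverts it from R to S, while C8 keeps its oxygen and its S configuration, so the aryl group and CH2OTr end up trans. The step needs attack at C7 and not at C8, which is secured by benzylic activation of C7 and by the inductive and steric retardation of C8 through its CH2OTr group; it also needs closure at the C–F carbon and not a Smiles shift at the carbon bearing Oa, which is secured because only the C–F carbon is para to the formyl group. The MOM acetal and the trityl ether are inert to carbonate and fluoride and cannot migrate to the alkoxide.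

Step 7
Reactants: 10 trans-(2S,3S)-3-[3,5-dimethoxy-4-(methoxymethoxy)phenyl]-2-[(triphenylmethoxy)methyl]-2,3-dihydro-1,4-benzodioxine-6-carbaldehyde
Product: 11 (2E)-3-{(2S,3S)-3-[3,5-dimethoxy-4-(methoxymethoxy)phenyl]-2-[(triphenylmethoxy)methyl]-2,3-dihydro-1,4-benzodioxin-6-yl}prop-2-enal
Conditions: Ph3P=CHCHO (1.3 equiv), toluene, 80 °C
Reagents that add atoms: (triphenylphosphoranylidene)acetaldehyde, O=CC=P(c1ccccc1)(c1ccccc1)c1ccccc1
Why: Wittig olefination with a formyl-stabilised ylide, which is (E)-selective and runs under neutral conditions, so the acetal, the trityl ether and both stereocentres are left untouched.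

Step 8
Reactants: 11 (2E)-3-{(2S,3S)-3-[3,5-dimethoxy-4-(methoxymethoxy)phenyl]-2-[(triphenylmethoxy)methyl]-2,3-dihydro-1,4-benzodioxin-6-yl}prop-2-enal
Product: 12 (2E)-3-[(2S,3S)-3-(4-hydroxy-3,5-dimethoxyphenyl)-2-(hydroxymethyl)-2,3-dihydro-1,4-benzodioxin-6-yl]prop-2-enal (target)
Conditions: 3 M aq HCl/THF (1:4), rt to 40 °C
Reagents that add atoms: none
Why: acid-catalysed acetal hydrolysis of the aryl MOM ether and SN1 cleavage of the trityl ether in one operation; dilute acid at this temperature should neither ionise the C7–Oa bond nor affect the enal, so the trans-(S,S) configuration is kept.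

**Compound list**

1 | propargyl alcohol (prop-2-yn-1-ol) | C#CCO | starting material
2 | 3-(triphenylmethoxy)prop-1-yne | C#CCOC(c1ccccc1)(c1ccccc1)c1ccccc1 | intermediate
3 | 4-bromo-2,6-dimethoxyphenol | COc1cc(Br)cc(OC)c1O | starting material
4 | 5-bromo-1,3-dimethoxy-2-(methoxymethoxy)benzene | COCOc1c(OC)cc(Br)cc1OC | intermediate
5 | 1,3-dimethoxy-2-(methoxymethoxy)-5-[3-(triphenylmethoxy)prop-1-yn-1-yl]benzene | COCOc1c(OC)cc(C#CCOC(c2ccccc2)(c2ccccc2)c2ccccc2)cc1OC | intermediate
6 | 1,3-dimethoxy-2-(methoxymethoxy)-5-[(1Z)-3-(triphenylmethoxy)prop-1-en-1-yl]benzene | COCOc1c(OC)cc(/C=C\COC(c2ccccc2)(c2ccccc2)c2ccccc2)cc1OC | intermediate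
7 | (2R,3S)-2-[3,5-dimethoxy-4-(methoxymethoxy)phenyl]-3-[(triphenylmethoxy)methyl]oxirane (cis) | COCOc1c(OC)cc([C@H]2O[C@H]2COC(c3ccccc3)(c3ccccc3)c3ccccc3)cc1OC | intermediate
8 | 4-fluoro-3-hydroxybenzaldehyde | O=Cc1ccc(F)c(O)c1 | starting material
9 | 4-fluoro-3-{[(1S,2S)-1-[3,5-dimethoxy-4-(methoxymethoxy)phenyl]-2-hydroxy-3-(triphenylmethoxy)propyl]oxy}benzaldehyde (present as its caesium alkoxide, not isolated) | COCOc1c(OC)cc([C@H](Oc2cc(C=O)ccc2F)[C@@H](O)COC(c3ccccc3)(c3ccccc3)c3ccccc3)cc1OC | intermediate
10 | trans-(2S,3S)-3-[3,5-dimethoxy-4-(methoxymethoxy)phenyl]-2-[(triphenylmethoxy)methyl]-2,3-dihydro-1,4-benzodioxine-6-carbaldehyde | COCOc1c(OC)cc([C@@H]2Oc3cc(C=O)ccc3O[C@H]2COC(c4ccccc4)(c4ccccc4)c4ccccc4)cc1OC | intermediate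
11 | (2E)-3-{(2S,3S)-3-[3,5-dimethoxy-4-(methoxymethoxy)phenyl]-2-[(triphenylmethoxy)methyl]-2,3-dihydro-1,4-benzodioxin-6-yl}prop-2-enal | COCOc1c(OC)cc([C@@H]2Oc3cc(/C=C/C=O)ccc3O[C@H]2COC(c4ccccc4)(c4ccccc4)c4ccccc4)cc1OC | intermediate
12 | (2E)-3-[(2S,3S)-3-(4-hydroxy-3,5-dimethoxyphenyl)-2-(hydroxymethyl)-2,3-dihydro-1,4-benzodioxin-6-yl]prop-2-enal | COc1cc([C@@H]2Oc3cc(/C=C/C=O)ccc3O[C@H]2CO)cc(OC)c1O | target

**Step count**

Total step count: 8 (steps 1 and 2 each prepare one coupling partner).
Longest linear sequence: 7 steps (3 → 4 → 5 → 6 → 7 → 10 → 11 → 12; the same length from 1 through 2).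

**Steps most likely to fail**

Step 6. Once Oa is alkylated, the fluorinated ring of 9 is activated toward any phenoxide still present. Intermolecular diaryl ether formation can then compete with closure by the sparsely populated C8 alkoxide. A slow opening of the hindered cis-epoxide would lengthen this exposure, and partial attack at C8 would lead to the regioisomeric dioxane. The fallback sets out from 7 and returns at 10: the two bond formations are separated and the aryl C–Ob bond is made by cross-coupling instead of SNAr. Opening of 7 with commercial 4-bromo-3-hydroxybenzaldehyde (O=Cc1ccc(Br)c(O)c1; K2CO3, DMF, 80 °C) should give 4-bromo-3-{[(1S,2S)-1-[3,5-dimethoxy-4-(methoxymethoxy)phenyl]-2-hydroxy-3-(triphenylmethoxy)propyl]oxy}benzaldehyde F1. The bromoarene is inert to SNAr, so an excess of phenoxide can be used. Intramolecular palladium-catalysed etherification of F1 (Pd(OAc)2, 2-(di-tert-butylphosphino)-1,1'-binaphthyl, Cs2CO3, toluene, 80 °C; Buchwald-type C–O coupling) would then close the dioxane and give 10.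

Step 5. Bond rotation in the benzylic radical intermediate before ring closure would leak material to the trans-epoxide, which would end up as the cis-dioxane. Facial discrimination may be lowered by the bulky trityloxymethyl group, and the electron-rich ring could be chlorinated if the pH of the hypochlorite drifts. The fallback sets out from 4 and 1 and returns at 7: reagent-controlled epoxidation of the free allylic alcohol. Sonogashira coupling of 4 with 1 (PdCl2(PPh3)2, CuI, Et3N, 70 °C) should give 3-[3,5-dimethoxy-4-(methoxymethoxy)phenyl]prop-2-yn-1-ol F2. Semihydrogenation (H2, Pd/CaCO3/Pb(OAc)2, quinoline, EtOAc) should give (2Z)-3-[3,5-dimethoxy-4-(methoxymethoxy)phenyl]prop-2-en-1-ol F3. Sharpless asymmetric epoxidation (Ti(OiPr)4, L-(+)-diisopropyl tartrate, tBuOOH, 4 Å molecular sieves, CH2Cl2, −20 °C) should give [(2S,3R)-3-[3,5-dimethoxy-4-(methoxymethoxy)phenyl]oxiran-2-yl]methanol F4; the L-tartrate directs oxygen to the face that gives the 2S,3R epoxy alcohol from a Z-allylic alcohol. Tritylation (TrCl, Et3N, DMAP, CH2Cl2) would then give 7.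

Step 7. The product enal can itself be olefinated by the ylide, extending the chain to the dienal, and the alkoxy-substituted benzaldehyde reacts slowly, so over-reaction and incomplete conversion may overlap. The fallback sets out from 10 and returns at 11. Horner–Wadsworth–Emmons reaction with triethyl phosphonoacetate (NaH, THF, 0 °C) should give ethyl (2E)-3-{(2S,3S)-3-[3,5-dimethoxy-4-(methoxymethoxy)phenyl]-2-[(triphenylmethoxy)methyl]-2,3-dihydro-1,4-benzodioxin-6-yl}prop-2-enoate F5. Reduction with iBu2AlH (CH2Cl2, −78 °C) should give (2E)-3-{(2S,3S)-3-[3,5-dimethoxy-4-(methoxymethoxy)phenyl]-2-[(triphenylmethoxy)methyl]-2,3-dihydro-1,4-benzodioxin-6-yl}prop-2-en-1-ol F6. Oxidation with MnO2 (CH2Cl2, rt) would give 11.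

**Further compounds**

F1 | step 6 | 4-bromo-3-{[(1S,2S)-1-[3,5-dimethoxy-4-(methoxymethoxy)phenyl]-2-hydroxy-3-(triphenylmethoxy)propyl]oxy}benzaldehyde | COCOc1c(OC)cc([C@H](Oc2cc(C=O)ccc2Br)[C@@H](O)COC(c3ccccc3)(c3ccccc3)c3ccccc3)cc1OC
F2 | step 5 | 3-[3,5-dimethoxy-4-(methoxymethoxy)phenyl]prop-2-yn-1-ol | COCOc1c(OC)cc(C#CCO)cc1OC
F3 | step 5 | (2Z)-3-[3,5-dimethoxy-4-(methoxymethoxy)phenyl]prop-2-en-1-ol | COCOc1c(OC)cc(/C=C\CO)cc1OC
F4 | step 5 | [(2S,3R)-3-[3,5-dimethoxy-4-(methoxymethoxy)phenyl]oxiran-2-yl]methanol | COCOc1c(OC)cc([C@H]2O[C@H]2CO)cc1OC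
F5 | step 7 | ethyl (2E)-3-{(2S,3S)-3-[3,5-dimethoxy-4-(methoxymethoxy)phenyl]-2-[(triphenylmethoxy)methyl]-2,3-dihydro-1,4-benzodioxin-6-yl}prop-2-enoate | COCOc1c(OC)cc([C@@H]2Oc3cc(/C=C/C(=O)OCC)ccc3O[C@H]2COC(c4ccccc4)(c4ccccc4)c4ccccc4)cc1OC
F6 | step 7 | (2E)-3-{(2S,3S)-3-[3,5-dimethoxy-4-(methoxymethoxy)phenyl]-2-[(triphenylmethoxy)methyl]-2,3-dihydro-1,4-benzodioxin-6-yl}prop-2-en-1-ol | COCOc1c(OC)cc([C@@H]2Oc3cc(/C=C/CO)ccc3O[C@H]2COC(c4ccccc4)(c4ccccc4)c4ccccc4)cc1OC
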